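**Retrosynthetic overview**
1. The strategy rests on ring F: O1' links the benzylic carbon C2' to the ring D carbon C8a', which lies between C8' (bonded to C4 of the upper flavan) and C4a' (bonded to C4'). Ring F is therefore opened at O1'–C8a', which leaves an aryl triflate and an open C4'–C3'–C2' chain whose three stereocenters are fixed before closure.
2. The chain is grown from a ring D aldehyde (C4'): an Evans syn glycolate aldol sets C4' and C3', and chelation-controlled addition of the ring E aryl Grignard reagent to the C2' aldehyde sets C2'.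
3. The C4–C8' bond comes from addition of a ring D aryllithium to the C4 ketone of perbenzylated (+)-epicatechin, followed by ionic hydrogenation to the all-cis 4-arylflavan; ortho-formylation and triflation then arm ring D.
4. Ring order: rings A, B and C come from the chiral pool, rings D and E enter as arenes, and ring F is closed last by palladium aryl etherification; fluoride and hydrogenolysis finish.

Key step: step 16

Assumption: (+)-epicatechin, the (2S,3S) enantiomer, is taken as a catalogue compound; unprimed locants refer to the upper flavan (rings A, B, C) and primed locants to the lower one (rings D, E, F).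

**Route**

Step 1
Reactants: 1 (+)-epicatechin
Product: 2 5,7,3',4'-tetra-O-benzyl-(+)-epicatechin
Conditions: BnBr (4.4 equiv), K2CO3, DMF, 0 °C to rt
Reagents that add atoms: benzyl bromide, BrCc1ccccc1
Why: Williamson etherification in which K2CO3 deprotonates only the four phenols, so the C3 alcohol stays free and C2 and C3 are untouched.

Step 2
Reactants: 2 5,7,3',4'-tetra-O-benzyl-(+)-epicatechin
Product: 3 3,5,7,3',4'-penta-O-benzyl-(+)-epicatechin
Conditions: NaH, BnBr, Bu4NI (cat.), DMF, 0 °C to rt
Reagents that add atoms: benzyl bromide, BrCc1ccccc1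
Why: Williamson etherification of the secondary C3 alkoxide, which places the same robust ether on O3 that the lower unit will carry on O3'.

Step 3
Reactants: 3 3,5,7,3',4'-penta-O-benzyl-(+)-epicatechin
Product: 4 penta-O-benzyl-(+)-epicatechin-4-ol (4-OH trans to the 3-benzyloxy group)
Conditions: DDQ (2 equiv), CH2Cl2/H2O, rt
Reagents that add atoms: water, O
Why: DDQ benzylic oxidation, in which hydride abstraction at C4 (activated by the ring A oxygens at C5 and C7) gives a cation that water should capture anti to the C3 substituent; the C4 configuration is irrelevant because it is oxidized next.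

Step 4
Reactants: 4 penta-O-benzyl-(+)-epicatechin-4-ol
Product: 5 (2S,3R)-3,5,7-tris(benzyloxy)-2-[3,4-bis(benzyloxy)phenyl]chroman-4-one (2,3-cis)
Conditions: Dess–Martin periodinane, CH2Cl2, 0 °C to rt
Reagents that add atoms: none
Why: Dess–Martin oxidation of the secondary benzylic alcohol under near-neutral conditions, which should spare the epimerizable C3 center of the cis ketone.

Step 5
Reactants: 6 3,5-bis(benzyloxy)phenol
Product: 7 1,3-bis(benzyloxy)-5-(methoxymethoxy)benzene
Conditions: MOMCl, i-Pr2NEt, CH2Cl2, 0 °C to rt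
Reagents that add atoms: chloromethyl methyl ether, COCCl
Why: Acetal formation on the phenol installs the metalation-directing group on the oxygen that will become O(C8a') and distinguishes it from the two benzyl ethers.

Step 6
Reactants: 7 1,3-bis(benzyloxy)-5-(methoxymethoxy)benzene; 5 2,3-cis chroman-4-one
Product: 9 penta-O-benzyl-(+)-epicatechin bearing at C4 a hydroxyl and the 2,4-bis(benzyloxy)-6-(methoxymethoxy)phenyl group (aryl trans to the 3-benzyloxy group), via aryllithium 8 (not isolated)
Conditions: 7 (2.5 equiv), n-BuLi, THF, 0 °C; then 5, THF, −78 to 0 °C; then H2O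
Reagents that add atoms: none
Why: Directed ortho-metalation in which the MOM ether steers n-BuLi to either of the two equivalent ring positions between OMOM and OBn, followed by 1,2-addition of the 2,6-dioxygenated aryllithium to the C4 ketone to form the C4–C8' bond; the carbinol configuration is erased in step 7.

Step 7
Reactants: 9 C4 tertiary alcohol
Product: 10 all-cis 4-[2,4-bis(benzyloxy)-6-hydroxyphenyl]-penta-O-benzyl-(+)-epicatechin (C4 aryl cis to the C3 benzyloxy and C2 aryl groups; ring D phenol at C8a' free)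
Conditions: Bu3SnH (6 equiv), CF3CO2H, CH2Cl2, 0 °C to rt
Reagents that add atoms: none
Why: Ionic hydrogenation, in which acid ionizes the doubly benzylic tertiary alcohol and Bu3SnH delivers hydride to the C4 cation on the face anti to the cis C2 aryl and C3 benzyloxy groups, setting C4 with the ring D aryl cis to both, while the same acid cleaves the MOM acetal and the stannane reduces the methoxymethyl cation.

Step 8
Reactants: 10 all-cis 4-arylflavan phenol
Product: 11 ring D salicylaldehyde (formyl at C4a' and hydroxyl at C8a' with benzyloxy groups at C5' and C7' and the all-cis flavan at C8')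
Conditions: MgCl2, Et3N, (CH2O)n, THF, reflux
Reagents that add atoms: paraformaldehyde (reacts as formaldehyde), C=O
Why: Casnati–Skattebøl ortho-formylation, in which the magnesium phenoxide delivers formaldehyde to its only free ortho position C4a' and a second formaldehyde oxidizes the resulting benzylic alkoxide to the aldehyde.

Step 9
Reactants: 11 ring D salicylaldehyde
Product: 12 C8a' aryl triflate of the ring D aldehyde
Conditions: Tf2O, pyridine, CH2Cl2, 0 °C
Reagents that add atoms: triflic anhydride, O=S(=O)(OS(=O)(=O)C(F)(F)F)C(F)(F)F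
Why: O-Sulfonylation of the hydrogen-bonded phenol installs the leaving group for the key step and leaves a non-enolizable aldehyde for the aldol.

Step 10
Reactants: 13 (R)-4-benzyloxazolidin-2-one; 14 benzyloxyacetyl chloride
Product: 15 (R)-4-benzyl-3-[(benzyloxy)acetyl]oxazolidin-2-one
Conditions: n-BuLi, THF, −78 °C; then 14, −78 to 0 °C
Reagents that add atoms: none
Why: N-Acylation of the lithiated oxazolidinone by the acid chloride gives the glycolate imide that carries O3' as its benzyl ether.

Step 11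
Reactants: 15 glycolate imide; 12 ring D aldehyde triflate
Product: 17 syn aldol adduct (4R)-4-benzyl-3-[(2R,3S)-2-benzyloxy-3-hydroxy-3-aryl-propanoyl]oxazolidin-2-one in which the aryl group is ring D of 12, via boron enolate 16 (not isolated)
Conditions: 15, Bu2BOTf, Et3N, CH2Cl2, −78 to 0 °C; then 12, −78 to 0 °C; then pH 7 buffer, MeOH, H2O2, 0 °C
Reagents that add atoms: none
Why: Evans syn glycolate aldol, in which the Z boron enolate reacts through a chair Zimmerman–Traxler transition state on the enolate face anti to the auxiliary benzyl group, so that the (R)-auxiliary sets C4' and C3' syn with the absolute configuration of the target irrespective of the remote flavan stereocenters.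

Step 12
Reactants: 17 syn aldol adduct
Product: 18 N-methoxy-N-methyl amide with free C4' hydroxyl
Conditions: MeNH(OMe)·HCl, AlMe3, CH2Cl2, −10 to 0 °C; then aq. KNaC4H4O6
Reagents that add atoms: N,O-dimethylhydroxylamine hydrochloride, CNOC.Cl
Why: Weinreb transamidation by the aluminium amide, assisted by the free β-hydroxyl, cleaves the exocyclic imide carbonyl selectively and releases the auxiliary without touching C3'.

Step 13
Reactants: 18 Weinreb amide
Product: 19 C4' tert-butyldimethylsilyl ether of the Weinreb amide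
Conditions: TBSOTf, 2,6-lutidine, CH2Cl2, 0 °C
Reagents that add atoms: tert-butyldimethylsilyl triflate, CC(C)(C)[Si](C)(C)OS(=O)(=O)C(F)(F)F
Why: Silylation with the silyl triflate caps the hindered benzylic C4' hydroxyl with a poorly chelating group, which blocks retro-aldol cleavage and leaves O3' as the only chelating site for step 15.

Step 14
Reactants: 19 silylated Weinreb amide
Product: 20 (2R,3S)-2-benzyloxy-3-silyloxy-3-aryl-propanal (C2' aldehyde)
Conditions: i-Bu2AlH, THF, −78 °C; then aq. KNaC4H4O6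
Reagents that add atoms: none
Why: Weinreb amide reduction stops at the stable chelated tetrahedral aluminate, which releases the α-benzyloxy aldehyde only on work-up and so avoids over-reduction and epimerization at C3'.

Step 15
Reactants: 20 C2' aldehyde; 21 4-bromo-1,2-bis(benzyloxy)benzene
Product: 23 open-chain precursor with free C2' hydroxyl (C4' silyl ether and C3' benzyl ether with ring E on C2' and the C8a' triflate on ring D; chain all-syn), via Grignard reagent 22 (not isolated)
Conditions: 21, Mg, THF, rt; then 20, MgBr2·OEt2, CH2Cl2, −78 °C; then H2O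
Reagents that add atoms: none
Why: Cram-chelate controlled Grignard addition, in which magnesium bridges the aldehyde oxygen and the C3' benzyloxy oxygen and the aryl group enters from the face opposite the bulky C4' substituent, which should give the 2',3'-syn alcohol with C2' configured as in the target.

Step 16
Reactants: 23 open-chain precursor
Product: 24 protected dimer with ring F closed (C4' silyl ether and ten benzyl ethers)
Conditions: Pd2(dba)3 (5 mol %), 2-di-tert-butylphosphino-2',4',6'-triisopropylbiphenyl (12 mol %), Cs2CO3, toluene, 80 °C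
Reagents that add atoms: none
Why: Zerovalent palladium carrying the bulky phosphine inserts into the C8a'–OTf bond, Cs2CO3 deprotonates the palladium-bound C2' hydroxyl, and C–O reductive elimination from the aryl(alkoxo) divalent palladium complex forms O1'–C8a'. The closest known reaction type is the palladium-catalysed intramolecular etherification of aryl halides and sulfonates with secondary alcohols that gives chromans. Ring F closes as a six-membered ring at the aryl carbon through a seven-membered palladacycle. No stereocenter is formed and no bond to C2', C3' or C4' is broken, so the alcohol oxygen becomes O1' with retention at C2' and the three centers set in steps 11 and 15 pass unchanged into the ring. The step needs reductive elimination to outrun β-hydride elimination of the C2' alkoxide and S–O cleavage of the triflate. The electron-rich di-tert-butyl biarylphosphine, the poorly soluble carbonate in toluene and the two ortho substituents at C8a', which crowd the metal and speed reductive elimination, should secure this.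

Step 17
Reactants: 24 protected dimer with C4' silyl ether
Product: 25 deca-O-benzyl dimer with free C4' hydroxyl
Conditions: Bu4NF, THF, 0 °C to rt
Reagents that add atoms: none
Why: Fluoride desilylation is carried out while all phenols are still benzylated, so no phenoxide can expel the C4' oxygen.

Step 18
Reactants: 25 deca-O-benzyl dimer
Product: 26 target CNP0114173.1 with upper unit (2S,3S,4R) and lower unit (2'R,3'R,4'S)
Conditions: H2 (1 atm), Pd(OH)2 on carbon, THF/MeOH, rt
Reagents that add atoms: none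
Why: Hydrogenolysis of the ten benzyl ethers under neutral conditions should release the polyphenol without acid, which the C4' benzylic alcohol would not tolerate.

**Compound list**

1 | (+)-epicatechin, (2S,3S) | Oc1cc(O)c2c(c1)O[C@@H](c1ccc(O)c(O)c1)[C@@H](O)C2 | starting material
2 | 5,7,3',4'-tetra-O-benzyl-(+)-epicatechin | c9ccccc9COc1cc(OCc9ccccc9)c2c(c1)O[C@@H](c1ccc(OCc9ccccc9)c(OCc9ccccc9)c1)[C@@H](O)C2 | intermediate
3 | 3,5,7,3',4'-penta-O-benzyl-(+)-epicatechin | c9ccccc9COc1cc(OCc9ccccc9)c2c(c1)O[C@@H](c1ccc(OCc9ccccc9)c(OCc9ccccc9)c1)[C@@H](OCc9ccccc9)C2 | intermediate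
4 | penta-O-benzyl-(+)-epicatechin-4-ol, 4-OH trans to 3-OBn | c9ccccc9COc1cc(OCc9ccccc9)c2c(c1)O[C@@H](c1ccc(OCc9ccccc9)c(OCc9ccccc9)c1)[C@@H](OCc9ccccc9)[C@@H]2O | intermediate
5 | (2S,3R)-3,5,7-tris(benzyloxy)-2-[3,4-bis(benzyloxy)phenyl]chroman-4-one, 2,3-cis | c9ccccc9COc1cc(OCc9ccccc9)c2c(c1)O[C@@H](c1ccc(OCc9ccccc9)c(OCc9ccccc9)c1)[C@@H](OCc9ccccc9)C2=O | intermediate
6 | 3,5-bis(benzyloxy)phenol | Oc1cc(OCc2ccccc2)cc(OCc2ccccc2)c1 | starting material
7 | 1,3-bis(benzyloxy)-5-(methoxymethoxy)benzene | COCOc1cc(OCc2ccccc2)cc(OCc2ccccc2)c1 | intermediate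
8 | 2,4-bis(benzyloxy)-6-(methoxymethoxy)phenyllithium | [Li]c1c(OCOC)cc(OCc2ccccc2)cc1OCc1ccccc1 | intermediate
9 | C4 tertiary alcohol: penta-O-benzyl-(+)-epicatechin with 4-OH (cis to 3-OBn) and 4-[2,4-bis(benzyloxy)-6-(methoxymethoxy)phenyl] | c9ccccc9COc1cc(OCc9ccccc9)c2c(c1)O[C@@H](c1ccc(OCc9ccccc9)c(OCc9ccccc9)c1)[C@@H](OCc9ccccc9)[C@]2(O)c1c(OCOC)cc(OCc9ccccc9)cc1OCc9ccccc9 | intermediate
10 | all-cis 4-[2,4-bis(benzyloxy)-6-hydroxyphenyl]-penta-O-benzyl-(+)-epicatechin | c9ccccc9COc1cc(OCc9ccccc9)c2c(c1)O[C@@H](c1ccc(OCc9ccccc9)c(OCc9ccccc9)c1)[C@@H](OCc9ccccc9)[C@H]2c1c(O)cc(OCc9ccccc9)cc1OCc9ccccc9 | intermediate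
11 | ring D salicylaldehyde: as 10 with formyl at C4a' (ortho to the C8a' hydroxyl) | c9ccccc9COc1cc(OCc9ccccc9)c2c(c1)O[C@@H](c1ccc(OCc9ccccc9)c(OCc9ccccc9)c1)[C@@H](OCc9ccccc9)[C@H]2c1c(O)c(C=O)c(OCc9ccccc9)cc1OCc9ccccc9 | intermediate
12 | C8a' aryl triflate of 11 | c9ccccc9COc1cc(OCc9ccccc9)c2c(c1)O[C@@H](c1ccc(OCc9ccccc9)c(OCc9ccccc9)c1)[C@@H](OCc9ccccc9)[C@H]2c1c(OS(=O)(=O)C(F)(F)F)c(C=O)c(OCc9ccccc9)cc1OCc9ccccc9 | intermediate
13 | (R)-4-benzyloxazolidin-2-one | O=C1OC[C@@H](Cc2ccccc2)N1 | starting material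
14 | benzyloxyacetyl chloride | O=C(Cl)COCc1ccccc1 | starting material
15 | (R)-4-benzyl-3-[(benzyloxy)acetyl]oxazolidin-2-one | O=C1OC[C@@H](Cc2ccccc2)N1C(=O)COCc1ccccc1 | intermediate
16 | Z dibutylboron enolate of 15 | CCCCB(CCCC)O/C(=C\OCc1ccccc1)N1[C@H](Cc2ccccc2)COC1=O | intermediate
17 | syn aldol adduct, (4R)-4-benzyl-3-[(2R,3S)-2-benzyloxy-3-hydroxy-3-(ring D aryl)propanoyl]oxazolidin-2-one | c9ccccc9COc1cc(OCc9ccccc9)c2c(c1)O[C@@H](c1ccc(OCc9ccccc9)c(OCc9ccccc9)c1)[C@@H](OCc9ccccc9)[C@H]2c1c(OS(=O)(=O)C(F)(F)F)c([C@H](O)[C@@H](OCc9ccccc9)C(=O)N3C(=O)OC[C@H]3Cc3ccccc3)c(OCc9ccccc9)cc1OCc9ccccc9 | intermediate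
18 | Weinreb amide with free C4' hydroxyl | c9ccccc9COc1cc(OCc9ccccc9)c2c(c1)O[C@@H](c1ccc(OCc9ccccc9)c(OCc9ccccc9)c1)[C@@H](OCc9ccccc9)[C@H]2c1c(OS(=O)(=O)C(F)(F)F)c([C@H](O)[C@@H](OCc9ccccc9)C(=O)N(C)OC)c(OCc9ccccc9)cc1OCc9ccccc9 | intermediate
19 | C4' tert-butyldimethylsilyl ether of 18 | c9ccccc9COc1cc(OCc9ccccc9)c2c(c1)O[C@@H](c1ccc(OCc9ccccc9)c(OCc9ccccc9)c1)[C@@H](OCc9ccccc9)[C@H]2c1c(OS(=O)(=O)C(F)(F)F)c([C@H](O[Si](C)(C)C(C)(C)C)[C@@H](OCc9ccccc9)C(=O)N(C)OC)c(OCc9ccccc9)cc1OCc9ccccc9 | intermediate
20 | C2' aldehyde, (2R,3S)-2-benzyloxy-3-silyloxy-3-(ring D aryl)propanal | c9ccccc9COc1cc(OCc9ccccc9)c2c(c1)O[C@@H](c1ccc(OCc9ccccc9)c(OCc9ccccc9)c1)[C@@H](OCc9ccccc9)[C@H]2c1c(OS(=O)(=O)C(F)(F)F)c([C@H](O[Si](C)(C)C(C)(C)C)[C@@H](OCc9ccccc9)C=O)c(OCc9ccccc9)cc1OCc9ccccc9 | intermediate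
21 | 4-bromo-1,2-bis(benzyloxy)benzene | Brc1ccc(OCc2ccccc2)c(OCc2ccccc2)c1 | starting material
22 | 3,4-bis(benzyloxy)phenylmagnesium bromide | Br[Mg]c1ccc(OCc2ccccc2)c(OCc2ccccc2)c1 | intermediate
23 | open-chain precursor: ring D triflate with all-syn C4'(OTBS)–C3'(OBn)–C2'(OH) chain ending in ring E | c9ccccc9COc1cc(OCc9ccccc9)c2c(c1)O[C@@H](c1ccc(OCc9ccccc9)c(OCc9ccccc9)c1)[C@@H](OCc9ccccc9)[C@H]2c1c(OS(=O)(=O)C(F)(F)F)c([C@H](O[Si](C)(C)C(C)(C)C)[C@@H](OCc9ccccc9)[C@H](O)c3ccc(OCc9ccccc9)c(OCc9ccccc9)c3)c(OCc9ccccc9)cc1OCc9ccccc9 | intermediate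
24 | protected dimer with ring F closed, C4' silyl ether | c9ccccc9COc1cc(OCc9ccccc9)c2c(c1)O[C@@H](c1ccc(OCc9ccccc9)c(OCc9ccccc9)c1)[C@@H](OCc9ccccc9)[C@H]2c1c(OCc9ccccc9)cc(OCc9ccccc9)c2c1O[C@H](c1ccc(OCc9ccccc9)c(OCc9ccccc9)c1)[C@H](OCc9ccccc9)[C@H]2O[Si](C)(C)C(C)(C)C | intermediate
25 | deca-O-benzyl dimer with free C4' hydroxyl | c9ccccc9COc1cc(OCc9ccccc9)c2c(c1)O[C@@H](c1ccc(OCc9ccccc9)c(OCc9ccccc9)c1)[C@@H](OCc9ccccc9)[C@H]2c1c(OCc9ccccc9)cc(OCc9ccccc9)c2c1O[C@H](c1ccc(OCc9ccccc9)c(OCc9ccccc9)c1)[C@H](OCc9ccccc9)[C@H]2O | intermediate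
26 | CNP0114173.1 | Oc1cc(O)c2c(c1)O[C@@H](c1ccc(O)c(O)c1)[C@@H](O)[C@H]2c1c(O)cc(O)c2c1O[C@H](c1ccc(O)c(O)c1)[C@H](O)[C@H]2O | target

**Step count**
Total: 18 steps. Longest linear sequence: 16 steps (1 to 26 through steps 1–4, 6–9 and 11–18).

**Steps most likely to fail**

Step 16. The triflate may be cleaved at sulfur by alkoxide or carbonate, the palladium alkoxide may undergo β-hydride elimination (net arene reduction and oxidation at C2'), oxidative addition at the doubly ortho-substituted carbon may be slow, and base may shift the silyl group from O4' to O2'. The fallback closes ring F at O1'–C2' instead and sets out from Weinreb amide 19. Grignard reagent 22 should add to 19 to give aryl ketone F1. Zn(BH4)2 in Et2O should reduce it under chelation control (zinc held between the ketone and the C3' benzyloxy oxygen) to the 2',3'-anti alcohol F2, the C2' epimer of 23. Et4NOH in aqueous dioxane should cleave the triflate to phenol F3. A Mitsunobu etherification (PPh3, DIAD, THF, 0 °C) should then join the C8a' phenol oxygen to C2' with inversion, and the route is rejoined at 24.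

Step 6. Metalation may occur at the ring position between the two benzyloxy groups or at a benzylic CH2, and the basic aryllithium may enolize or ring-open the hindered ketone instead of adding. The fallback sets out from phenol 6. I2 and NaHCO3 in aqueous THF should iodinate the position between the hydroxyl and a benzyloxy group to give 3,5-bis(benzyloxy)-2-iodophenol F4, and MOMCl with i-Pr2NEt should give the MOM ether F5. Iodine–lithium exchange with t-BuLi at −78 °C generates aryllithium 8 at a defined carbon, and CeCl3 converts it into the less basic arylcerium dichloride F6, which should add to ketone 5. The route is rejoined at 9.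

Step 18. The benzylic C4'–O bond on the electron-rich ring D may be cleaved by hydrogenolysis, or C4' may ionize, while the ten benzyl ethers are removed. The fallback reverses the order of the last two steps and sets out from 24. Hydrogenolysis over Pd(OH)2 on carbon with the silyl ether still in place should give the C4' silyl ether of the target F7, in which the bulky silyloxy group shields C4'. Bu4NF buffered with AcOH in THF should then remove the silyl group, and the route is rejoined at 26.

**Further compounds**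

F1 | step 16 | aryl ketone at C2' (C4' silyl ether, C3' benzyl ether, C8a' triflate) | c9ccccc9COc1cc(OCc9ccccc9)c2c(c1)O[C@@H](c1ccc(OCc9ccccc9)c(OCc9ccccc9)c1)[C@@H](OCc9ccccc9)[C@H]2c1c(OS(=O)(=O)C(F)(F)F)c([C@H](O[Si](C)(C)C(C)(C)C)[C@@H](OCc9ccccc9)C(=O)c3ccc(OCc9ccccc9)c(OCc9ccccc9)c3)c(OCc9ccccc9)cc1OCc9ccccc9
F2 | step 16 | 2',3'-anti alcohol, C2' epimer of 23 | c9ccccc9COc1cc(OCc9ccccc9)c2c(c1)O[C@@H](c1ccc(OCc9ccccc9)c(OCc9ccccc9)c1)[C@@H](OCc9ccccc9)[C@H]2c1c(OS(=O)(=O)C(F)(F)F)c([C@H](O[Si](C)(C)C(C)(C)C)[C@@H](OCc9ccccc9)[C@@H](O)c3ccc(OCc9ccccc9)c(OCc9ccccc9)c3)c(OCc9ccccc9)cc1OCc9ccccc9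
F3 | step 16 | C8a' phenol of F2 | c9ccccc9COc1cc(OCc9ccccc9)c2c(c1)O[C@@H](c1ccc(OCc9ccccc9)c(OCc9ccccc9)c1)[C@@H](OCc9ccccc9)[C@H]2c1c(O)c([C@H](O[Si](C)(C)C(C)(C)C)[C@@H](OCc9ccccc9)[C@@H](O)c3ccc(OCc9ccccc9)c(OCc9ccccc9)c3)c(OCc9ccccc9)cc1OCc9ccccc9
F4 | step 6 | 3,5-bis(benzyloxy)-2-iodophenol | Oc1cc(OCc2ccccc2)cc(OCc2ccccc2)c1I
F5 | step 6 | 1,5-bis(benzyloxy)-2-iodo-3-(methoxymethoxy)benzene | COCOc1cc(OCc2ccccc2)cc(OCc2ccccc2)c1I
F6 | step 6 | [2,4-bis(benzyloxy)-6-(methoxymethoxy)phenyl]cerium dichloride | Cl[Ce](Cl)c1c(OCOC)cc(OCc2ccccc2)cc1OCc1ccccc1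
F7 | step 18 | C4' tert-butyldimethylsilyl ether of the target | Oc1cc(O)c2c(c1)O[C@@H](c1ccc(O)c(O)c1)[C@@H](O)[C@H]2c1c(O)cc(O)c2c1O[C@H](c1ccc(O)c(O)c1)[C@H](O)[C@H]2O[Si](C)(C)C(C)(C)C
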